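**Retrosynthetic overview**

1. The last bond made is the ester C–O at the CH2O arm, by a Mitsunobu esterification of the free triol with ferulic acid that tolerates the phenols.
2. The benzyl CH2 on C4 is masked as a benzylic ether. This is a temporary second tetrahydrofuran (ring B: C3–CH2–O–CH(aryl)–C4) fused to the target ring (ring A), i.e. a furofuran with the (+)-pinoresinol configuration. Its benzylic C–O bond is later hydrogenolysed, steered to the guaiacyl side by a para-tosyloxy group on the syringyl ring; this also erases the stereocentre that controlled everything.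
3. Key disconnection: O1–C2 and C3–C4 of ring A together, back to an acyclic epoxy cinnamyl ether. The enabling feature is the terminal oxirane (O1–C5H2–C4H), held five atoms from the β-carbon C3 of the syringyl-conjugated C2=C3 double bond by the benzylic ether oxygen; that ether carbon is the only stereocentre that has to be set beforehand.
4. Ring order: ring B closes first (radical C–C closure), ring A second (C–O closure) in the same flask; ring B is opened in the next step.
5. The epoxy ether comes from a Williamson coupling of an epoxy alcohol (O-benzylvanillin, vinyl Grignard, Sharpless kinetic resolution) with a sinapyl-type bromide (syringaldehyde, tosylation, Wittig, reduction, bromination).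

Key step: step 8

Remark on locants: ring A is the tetrahydrofuran of the target (O1, C2 bearing the syringyl group, C3 bearing the CH2O arm, C4 bearing the benzyl group, C5); C7 is the benzylic carbon of the guaiacyl unit and C9 the CH2O carbon on C3. The sense of the kinetic resolution in step 2 is assumed to follow the usual Sharpless rule for secondary allylic alcohols.

**Route**

Step 1
Reactants: 1 4-(benzyloxy)-3-methoxybenzaldehyde; 2 vinylmagnesium bromide
Product: 3 (±)-1-[4-(benzyloxy)-3-methoxyphenyl]prop-2-en-1-ol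
Conditions: CH2=CHMgBr (1.2 equiv), THF, 0 °C; aq. NH4Cl
Reagents that add atoms: none
Why: Grignard 1,2-addition to the aldehyde should give the racemic allylic alcohol; the benzyl ether is inert and the neutral quench avoids allylic transposition of the electron-rich carbinol.

Step 2
Reactants: 3 (±)-1-[4-(benzyloxy)-3-methoxyphenyl]prop-2-en-1-ol
Product: 4 (R)-[4-(benzyloxy)-3-methoxyphenyl][(2S)-oxiran-2-yl]methanol
Conditions: Ti(Oi-Pr)4 (0.2 equiv), D-(−)-diisopropyl tartrate (0.25 equiv), t-BuOOH (0.45 equiv), 4 Å molecular sieves, CH2Cl2, −20 °C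
Reagents that add atoms: tert-butyl hydroperoxide, CC(C)(C)OO
Why: In this Sharpless kinetic resolution the D-(−)-tartrate catalyst should epoxidize the S enantiomer of 3 fast to the erythro epoxy alcohol, which fixes the carbinol centre (R in 4) that later steers the key step, while the slow R enantiomer of 3 stays behind and is removed by chromatography; the oxirane configuration itself is not needed later.

Step 3
Reactants: 5 4-hydroxy-3,5-dimethoxybenzaldehyde (syringaldehyde)
Product: 6 4-formyl-2,6-dimethoxyphenyl 4-methylbenzenesulfonate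
Conditions: TsCl (1.2 equiv), Et3N (1.5 equiv), DMAP (cat.), CH2Cl2, 0 °C to rt
Reagents that add atoms: 4-methylbenzenesulfonyl chloride, Cc1ccc(cc1)S(=O)(=O)Cl
Why: O-sulfonylation of the phenol installs a robust, electron-withdrawing group that survives hydride, base and single-electron reductants and later differentiates the two benzylic ethers.

Step 4
Reactants: 6 4-formyl-2,6-dimethoxyphenyl 4-methylbenzenesulfonate; 7 ethyl (triphenylphosphoranylidene)acetate
Product: 8 ethyl (2E)-3-[3,5-dimethoxy-4-(tosyloxy)phenyl]prop-2-enoate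
Conditions: toluene, 80 °C
Reagents that add atoms: none
Why: Wittig olefination with a stabilized ylide should give the E cinnamate under neutral conditions that leave the aryl sulfonate untouched.

Step 5
Reactants: 8 ethyl (2E)-3-[3,5-dimethoxy-4-(tosyloxy)phenyl]prop-2-enoate
Product: 9 4-[(1E)-3-hydroxyprop-1-en-1-yl]-2,6-dimethoxyphenyl 4-methylbenzenesulfonate
Conditions: i-Bu2AlH (2.3 equiv), CH2Cl2, −78 °C; aq. potassium sodium tartrate
Reagents that add atoms: none
Why: Hydride 1,2-reduction of the enoate should give the E allylic alcohol, the hindered aryl sulfonate being inert to i-Bu2AlH at low temperature.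

Step 6
Reactants: 9 4-[(1E)-3-hydroxyprop-1-en-1-yl]-2,6-dimethoxyphenyl 4-methylbenzenesulfonate
Product: 10 4-[(1E)-3-bromoprop-1-en-1-yl]-2,6-dimethoxyphenyl 4-methylbenzenesulfonate
Conditions: PBr3 (0.4 equiv), Et2O, 0 °C; used without storage
Reagents that add atoms: phosphorus tribromide, BrP(Br)Br
Why: Alcohol-to-bromide substitution with PBr3 should give the conjugated primary E bromide, which the tosyloxy group makes less prone to ionization than an electron-rich cinnamyl bromide.

Step 7
Reactants: 4 (R)-[4-(benzyloxy)-3-methoxyphenyl][(2S)-oxiran-2-yl]methanol; 10 4-[(1E)-3-bromoprop-1-en-1-yl]-2,6-dimethoxyphenyl 4-methylbenzenesulfonate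
Product: 11 4-[(1E)-3-{(R)-[4-(benzyloxy)-3-methoxyphenyl][(2S)-oxiran-2-yl]methoxy}prop-1-en-1-yl]-2,6-dimethoxyphenyl 4-methylbenzenesulfonate
Conditions: NaH (1.1 equiv) added to 4 and 10, n-Bu4NI (cat.), THF–DMF, −20 to 0 °C
Reagents that add atoms: none
Why: In this Williamson ether synthesis the C–O bond of the carbinol is not broken, so its configuration is retained, and having the reactive bromide present from the start at low temperature should trap the alkoxide before a Payne rearrangement can set in.

Step 8
Reactants: 11 4-[(1E)-3-{(R)-[4-(benzyloxy)-3-methoxyphenyl][(2S)-oxiran-2-yl]methoxy}prop-1-en-1-yl]-2,6-dimethoxyphenyl 4-methylbenzenesulfonate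
Product: 14 4-[(1S,3aR,4S,6aR)-4-[4-(benzyloxy)-3-methoxyphenyl]hexahydrofuro[3,4-c]furan-1-yl]-2,6-dimethoxyphenyl 4-methylbenzenesulfonate, via benzylic titanium alkoxide 12 (not isolated), via benzylic iodide 13 (not isolated)
Conditions: Cp2TiCl2 (2.5 equiv), Zn dust, THF, rt (Cp2TiCl formed in the flask), slow addition of 11; then I2 (1.3 equiv), rt to 50 °C, same flask
Reagents that add atoms: none
Why: Cp2TiCl, a single-electron reductant of trivalent titanium, should cleave the internal C–O bond of the oxirane to the secondary β-titanoxy radical at C4 (Nugent–RajanBabu reaction), which adds 5-exo-trig to the styrenyl β-carbon C3 through the benzylic ether tether (C3–C4 bond, temporary ring B); the benzylic radical at C2 is captured by a second Cp2TiCl to give 12, iodine converts the C–Ti bond into the benzylic iodide 13, and the titanium alkoxide on C5 displaces it 5-exo-tet (O1–C2 bond, ring A). The closest known reaction type is the titanocene-mediated radical cyclization of epoxy cinnamyl ethers with iodine work-up that gives furofuran lignans. The only stereocentre of 11 that counts is the benzylic ether carbon C7, because the oxirane carbon becomes a planar radical: in the chair-like transition state of the 5-hexenyl-type cyclization the C7 aryl group sits pseudo-equatorial, so the CH2O[Ti] arm on C4 should end trans to it and cis to the new arm on C3, which fixes C3 and C4 as R,R and the cis ring fusion. C2 is set in the ring-A closure, where the benzylic iodide can epimerize by iodide exchange and should close through the transition state that places the aryl group on the convex face (S). The step needs secondary-radical regiochemistry in the epoxide opening, cyclization faster than reduction of the radical, and face selectivity; these are secured by the terminal oxirane, by the fast styrene acceptor together with slow addition of 11, and by the fact that only the 3,4-cis isomer can close to the bicycle, so minor diastereomers stay monocyclic and are removed by chromatography at this stage.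

Step 9
Reactants: 14 4-[(1S,3aR,4S,6aR)-4-[4-(benzyloxy)-3-methoxyphenyl]hexahydrofuro[3,4-c]furan-1-yl]-2,6-dimethoxyphenyl 4-methylbenzenesulfonate
Product: 15 4-[(2S,3R,4R)-4-(4-hydroxy-3-methoxybenzyl)-3-(hydroxymethyl)tetrahydrofuran-2-yl]-2,6-dimethoxyphenyl 4-methylbenzenesulfonate
Conditions: H2 (1 atm), 10% Pd/C, EtOAc–MeOH, rt, stopped after uptake of two equivalents
Reagents that add atoms: none
Why: Catalytic hydrogenolysis should first remove the benzyl ether and then cleave the now para-hydroxy-activated benzylic C7–O bond of ring B (the pinoresinol-to-lariciresinol type of opening), while the C2–O1 bond is protected by the para-tosyloxy group and two meta-methoxy groups; C7 becomes CH2, so its stereocentre is erased on purpose and C2, C3 and C4 are untouched.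

Step 10
Reactants: 15 4-[(2S,3R,4R)-4-(4-hydroxy-3-methoxybenzyl)-3-(hydroxymethyl)tetrahydrofuran-2-yl]-2,6-dimethoxyphenyl 4-methylbenzenesulfonate
Product: 16 4-[(2S,3R,4R)-4-(4-hydroxy-3-methoxybenzyl)-3-(hydroxymethyl)tetrahydrofuran-2-yl]-2,6-dimethoxyphenol
Conditions: KOH (aq., 5 equiv), MeOH–THF, 60 °C; then dilute HCl to pH 5
Reagents that add atoms: none
Why: Alkaline hydrolysis of the aryl sulfonate by hydroxide attack at sulfur should free the syringyl phenol, the tetrahydrofuran and its three stereocentres being stable to base at this temperature.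

Step 11
Reactants: 16 4-[(2S,3R,4R)-4-(4-hydroxy-3-methoxybenzyl)-3-(hydroxymethyl)tetrahydrofuran-2-yl]-2,6-dimethoxyphenol; 17 (2E)-3-(4-hydroxy-3-methoxyphenyl)prop-2-enoic acid (ferulic acid)
Product: 18 [(2S,3R,4R)-2-(4-hydroxy-3,5-dimethoxyphenyl)-4-(4-hydroxy-3-methoxybenzyl)tetrahydrofuran-3-yl]methyl (2E)-3-(4-hydroxy-3-methoxyphenyl)prop-2-enoate
Conditions: PPh3 (1.3 equiv), diisopropyl azodicarboxylate (1.3 equiv, added last), 17 (1.2 equiv), THF, 0 °C to rt
Reagents that add atoms: none
Why: In this Mitsunobu esterification only the primary aliphatic alcohol is activated by the phosphonium betaine and the carboxylate, far more acidic than any of the phenols, should be the nucleophile, so the phenols need no protection; the reacting carbon is a CH2 and the E alkene is not touched.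

**Compound list**

1 | 4-(benzyloxy)-3-methoxybenzaldehyde | COc1cc(C=O)ccc1OCc1ccccc1 | starting material
2 | vinylmagnesium bromide | C=C[Mg]Br | starting material
3 | (±)-1-[4-(benzyloxy)-3-methoxyphenyl]prop-2-en-1-ol (racemate) | COc1cc(C(O)C=C)ccc1OCc1ccccc1 | intermediate
4 | (R)-[4-(benzyloxy)-3-methoxyphenyl][(2S)-oxiran-2-yl]methanol | COc1cc(ccc1OCc1ccccc1)[C@@H](O)[C@@H]1CO1 | intermediate
5 | 4-hydroxy-3,5-dimethoxybenzaldehyde (syringaldehyde) | COc1cc(C=O)cc(OC)c1O | starting material
6 | 4-formyl-2,6-dimethoxyphenyl 4-methylbenzenesulfonate | COc1cc(C=O)cc(OC)c1OS(=O)(=O)c1ccc(C)cc1 | intermediate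
7 | ethyl (triphenylphosphoranylidene)acetate | CCOC(=O)C=P(c1ccccc1)(c1ccccc1)c1ccccc1 | starting material
8 | ethyl (2E)-3-[3,5-dimethoxy-4-(tosyloxy)phenyl]prop-2-enoate | CCOC(=O)/C=C/c1cc(OC)c(OS(=O)(=O)c2ccc(C)cc2)c(OC)c1 | intermediate
9 | 4-[(1E)-3-hydroxyprop-1-en-1-yl]-2,6-dimethoxyphenyl 4-methylbenzenesulfonate | OC/C=C/c1cc(OC)c(OS(=O)(=O)c2ccc(C)cc2)c(OC)c1 | intermediate
10 | 4-[(1E)-3-bromoprop-1-en-1-yl]-2,6-dimethoxyphenyl 4-methylbenzenesulfonate | BrC/C=C/c1cc(OC)c(OS(=O)(=O)c2ccc(C)cc2)c(OC)c1 | intermediate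
11 | 4-[(1E)-3-{(R)-[4-(benzyloxy)-3-methoxyphenyl][(2S)-oxiran-2-yl]methoxy}prop-1-en-1-yl]-2,6-dimethoxyphenyl 4-methylbenzenesulfonate | COc1cc(ccc1OCc1ccccc1)[C@@H](OC/C=C/c1cc(OC)c(OS(=O)(=O)c2ccc(C)cc2)c(OC)c1)[C@@H]1CO1 | intermediate
12 | Cp2ClTi alkoxide of [(2S,3R,4R)-2-[4-(benzyloxy)-3-methoxyphenyl]-4-{[3,5-dimethoxy-4-(tosyloxy)phenyl](TiClCp2)methyl}tetrahydrofuran-3-yl]methanol, both epimers at the C–Ti carbon, Cp drawn sigma-bonded | COc1cc(ccc1OCc1ccccc1)[C@H]1OC[C@H](C([Ti](Cl)(C2C=CC=C2)C2C=CC=C2)c2cc(OC)c(OS(=O)(=O)c3ccc(C)cc3)c(OC)c2)[C@@H]1CO[Ti](Cl)(C1C=CC=C1)C1C=CC=C1 | intermediate (not isolated)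
13 | Cp2ClTi alkoxide of [(2S,3R,4R)-2-[4-(benzyloxy)-3-methoxyphenyl]-4-{[3,5-dimethoxy-4-(tosyloxy)phenyl]iodomethyl}tetrahydrofuran-3-yl]methanol, both epimers at the C–I carbon | COc1cc(ccc1OCc1ccccc1)[C@H]1OC[C@H](C(I)c2cc(OC)c(OS(=O)(=O)c3ccc(C)cc3)c(OC)c2)[C@@H]1CO[Ti](Cl)(C1C=CC=C1)C1C=CC=C1 | intermediate (not isolated)
14 | 4-[(1S,3aR,4S,6aR)-4-[4-(benzyloxy)-3-methoxyphenyl]hexahydrofuro[3,4-c]furan-1-yl]-2,6-dimethoxyphenyl 4-methylbenzenesulfonate | COc1cc(ccc1OCc1ccccc1)[C@H]1OC[C@H]2[C@@H]1CO[C@@H]2c1cc(OC)c(OS(=O)(=O)c2ccc(C)cc2)c(OC)c1 | intermediate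
15 | 4-[(2S,3R,4R)-4-(4-hydroxy-3-methoxybenzyl)-3-(hydroxymethyl)tetrahydrofuran-2-yl]-2,6-dimethoxyphenyl 4-methylbenzenesulfonate | OC[C@H]1[C@@H](Cc2ccc(O)c(OC)c2)CO[C@@H]1c1cc(OC)c(OS(=O)(=O)c2ccc(C)cc2)c(OC)c1 | intermediate
16 | 4-[(2S,3R,4R)-4-(4-hydroxy-3-methoxybenzyl)-3-(hydroxymethyl)tetrahydrofuran-2-yl]-2,6-dimethoxyphenol | OC[C@H]1[C@@H](Cc2ccc(O)c(OC)c2)CO[C@@H]1c1cc(OC)c(O)c(OC)c1 | intermediate
17 | (2E)-3-(4-hydroxy-3-methoxyphenyl)prop-2-enoic acid (ferulic acid) | COc1cc(/C=C/C(=O)O)ccc1O | starting material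
18 | [(2S,3R,4R)-2-(4-hydroxy-3,5-dimethoxyphenyl)-4-(4-hydroxy-3-methoxybenzyl)tetrahydrofuran-3-yl]methyl (2E)-3-(4-hydroxy-3-methoxyphenyl)prop-2-enoate | COc1cc(/C=C/C(=O)OC[C@H]2[C@@H](Cc3ccc(O)c(OC)c3)CO[C@@H]2c2cc(OC)c(O)c(OC)c2)ccc1O | target

**Step count and risks**

Total step count: 11. Longest linear sequence: 9 steps (steps 3 to 11, from syringaldehyde).

Steps most likely to fail:

1. Step 8. The benzylic radical may be reduced before it is captured, the iodine-triggered C–O closure at the tosyloxy-deactivated benzylic carbon may be slow or poorly face-selective, and an imperfect diastereomer ratio in the radical cyclization would, if not removed at the furofuran stage, surface as loss of enantiopurity once C7 is reduced. The fallback sets out from 11 and comes back at 14. The same Cp2TiCl cyclization is quenched with dilute HCl instead of iodine, the established furano-lignan variant, to give the monocyclic tetrahydrofuran alcohol F1, which is purified as one diastereomer. KOH in MeOH–THF removes the tosyl group to give the syringyl phenol F2. Ag2O in CH2Cl2 then oxidizes the 4-alkyl-2,6-dimethoxyphenol to its para-quinone methide, which the cis CH2OH group traps in a reversible 1,6-oxa-addition that should place the aryl group on the convex face, giving the furofuran phenol F3. TsCl and Et3N restore the sulfonate and deliver 14.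

2. Step 9. Hydrogenolysis may lose regioselectivity, either by over-reduction of the second benzylic C–O bond to a ring-opened diol or by cleavage on the syringyl side. The fallback sets out from 14 and comes back at 15. Ionic hydrogenation with Et3SiH and BF3·OEt2 in CH2Cl2 at −78 to −30 °C should ionize only the benzyloxy-activated benzylic carbon C7 and give the ring-opened benzyl ether alcohol F4. A short hydrogenation over 10% Pd/C then removes only the aryl benzyl ether, which cleaves far faster than the deactivated cyclic benzylic ether, and gives 15.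

3. Step 11. Competing O-alkylation of one of the three phenols by the activated alcohol, or sluggish activation of the β-branched primary alcohol, may erode the chemoselectivity of the esterification. The fallback sets out from 16 and 17 and comes back at 18. TBSOTf and 2,6-lutidine convert 16 into the tris-silyl ether F5, and PPTS in MeOH removes only the primary alkyl silyl ether to give the bis(aryl silyl ether) alcohol F6. Ferulic acid 17 with TBSCl and imidazole gives the silyl ester silyl ether F7, whose silyl ester is cleaved by K2CO3 in aqueous MeOH to the 4-O-silylated acid F8. Steglich-type coupling of F6 and F8 (EDC·HCl, DMAP, CH2Cl2) gives the tris-silylated ester F9, and Et3N·3HF in THF removes the three aryl silyl ethers without touching the ester, giving 18.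

**Further compounds**

F1 | step 8 | [(2S,3R,4R)-2-[4-(benzyloxy)-3-methoxyphenyl]-4-{[3,5-dimethoxy-4-(tosyloxy)phenyl]methyl}tetrahydrofuran-3-yl]methanol | COc1cc(ccc1OCc1ccccc1)[C@H]1OC[C@H](Cc2cc(OC)c(OS(=O)(=O)c3ccc(C)cc3)c(OC)c2)[C@@H]1CO
F2 | step 8 | 4-{[(3R,4R,5S)-5-[4-(benzyloxy)-3-methoxyphenyl]-4-(hydroxymethyl)tetrahydrofuran-3-yl]methyl}-2,6-dimethoxyphenol | COc1cc(ccc1OCc1ccccc1)[C@H]1OC[C@H](Cc2cc(OC)c(O)c(OC)c2)[C@@H]1CO
F3 | step 8 | 4-[(1S,3aR,4S,6aR)-4-[4-(benzyloxy)-3-methoxyphenyl]hexahydrofuro[3,4-c]furan-1-yl]-2,6-dimethoxyphenol | COc1cc(ccc1OCc1ccccc1)[C@H]1OC[C@H]2[C@@H]1CO[C@@H]2c1cc(OC)c(O)c(OC)c1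
F4 | step 9 | 4-[(2S,3R,4R)-4-[4-(benzyloxy)-3-methoxybenzyl]-3-(hydroxymethyl)tetrahydrofuran-2-yl]-2,6-dimethoxyphenyl 4-methylbenzenesulfonate | OC[C@H]1[C@@H](Cc2ccc(OCc3ccccc3)c(OC)c2)CO[C@@H]1c1cc(OC)c(OS(=O)(=O)c2ccc(C)cc2)c(OC)c1
F5 | step 11 | tris(tert-butyldimethylsilyl) ether of 16 (both phenols and the primary alcohol silylated) | CC(C)(C)[Si](C)(C)OC[C@H]1[C@@H](Cc2ccc(O[Si](C)(C)C(C)(C)C)c(OC)c2)CO[C@@H]1c1cc(OC)c(O[Si](C)(C)C(C)(C)C)c(OC)c1
F6 | step 11 | [(2S,3R,4R)-2-{4-[(tert-butyldimethylsilyl)oxy]-3,5-dimethoxyphenyl}-4-{4-[(tert-butyldimethylsilyl)oxy]-3-methoxybenzyl}tetrahydrofuran-3-yl]methanol | OC[C@H]1[C@@H](Cc2ccc(O[Si](C)(C)C(C)(C)C)c(OC)c2)CO[C@@H]1c1cc(OC)c(O[Si](C)(C)C(C)(C)C)c(OC)c1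
F7 | step 11 | tert-butyldimethylsilyl (2E)-3-{4-[(tert-butyldimethylsilyl)oxy]-3-methoxyphenyl}prop-2-enoate | COc1cc(/C=C/C(=O)O[Si](C)(C)C(C)(C)C)ccc1O[Si](C)(C)C(C)(C)C
F8 | step 11 | (2E)-3-{4-[(tert-butyldimethylsilyl)oxy]-3-methoxyphenyl}prop-2-enoic acid | COc1cc(/C=C/C(=O)O)ccc1O[Si](C)(C)C(C)(C)C
F9 | step 11 | tris(tert-butyldimethylsilyl) ether of 18 (all three phenols silylated) | COc1cc(/C=C/C(=O)OC[C@H]2[C@@H](Cc3ccc(O[Si](C)(C)C(C)(C)C)c(OC)c3)CO[C@@H]2c2cc(OC)c(O[Si](C)(C)C(C)(C)C)c(OC)c2)ccc1O[Si](C)(C)C(C)(C)C
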